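Ring A of the target is an acylphloroglucinol: C5, C7 and C8a carry oxygen and C4a carries the C4 carbonyl, the oxygenation pattern of a folded triketide. The route therefore rests on disconnecting the C4a–C8a bond. A 4-hydroxypyran-2-one with a cinnamoylmethyl chain at C6, a masked cinnamoyl triketo acid, is opened by Mg(OMe)2 and recyclised by Claisen condensation, which builds carbocyclic ring A and delivers the symmetrical 2',4',6'-trihydroxychalcone in one operation. Enzymatic oxa-Michael closure then sets C2 as S; Friedel–Crafts senecioylation at C8 and a Mannich-type methylene coupling at C6 with a separately made 6-ethyl-4-hydroxy-5-methylpyran-2-one complete the target.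

Key step: step 2

Assumption: recombinant chalcone isomerase (the Medicago sativa enzyme produced in Escherichia coli) is taken as an accessible biocatalyst and LiN(iPr)2 as a purchased solution; neither is counted as a starting material.

Step 1
Reactants: 1 4-hydroxy-6-methylpyran-2-one; 2 (E)-N-methoxy-N-methyl-3-phenylprop-2-enamide
Product: 3 4-hydroxy-6-[(E)-2-oxo-4-phenylbut-3-enyl]pyran-2-one
Conditions: LiN(iPr)2 (2.2 equiv), THF, −78 °C, 1 h; then 2 (0.9 equiv), −78 → −20 °C; cold 1 M HCl
Reagents that add atoms: none
Why: Two equivalents of LiN(iPr)2 remove first the hydroxyl proton and then a proton of the C6 methyl group of 1, and the resulting dianion reacts at its terminal carbon with the N-methoxy-N-methylamide 2 by 1,2-addition to a lithium-chelated tetrahedral adduct that neither adds a second time nor consumes further base and releases the ketone only on acid quench (C-acylation of a β-dicarbonyl dianion with a Weinreb amide).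

Step 2
Reactants: 3 4-hydroxy-6-[(E)-2-oxo-4-phenylbut-3-enyl]pyran-2-one
Product: 5 (E)-3-phenyl-1-(2,4,6-trihydroxyphenyl)prop-2-en-1-one, via methyl triketo ester magnesium chelate 4 (not isolated)
Conditions: Mg(OMe)2 (6 equiv), MeOH, reflux, Ar; then poured into ice-cold 1 M HCl (pH 2), EtOAc
Reagents that add atoms: none
Why: Methoxide adds to the lactone carbonyl of 3 and opens it to methyl triketo ester 4 (methanol enters here and leaves again), which divalent magnesium holds as a folded bis-enolate chelate, so that the carbon between the cinnamoyl ketone and the neighbouring ketone (the future C4a) attacks the magnesium-activated ester carbonyl (the future C8a), methoxide is expelled and the 2-acylcyclohexane-1,3,5-trione enolises irreversibly to the aromatic ring. The closest known reaction type is the Claisen (Dieckmann-type) recyclisation of 6-(2-oxoalkyl)-4-hydroxypyran-2-ones to acylphloroglucinols with Mg(OMe)2. Ring A closes in a 6-exo-trig mode, the ester C=O lying outside the new ring. No stereocentre is formed, and because the two oxygens ortho to the acyl group are equivalent it does not matter which of them later becomes O1. The selectivity needed is Claisen over aldol folding (attack of the ester α-carbon on the cinnamoyl ketone, which would lead to a stilbene carboxylate), and the substrate secures it because the methyl ester is the only good acyl electrophile while the ketones are masked as magnesium enolates and the other possible donor carbon could only close a four-membered ring. The chalcone stays open because it leaves the reaction as its magnesium phenoxide chelate and is set free only by fast cold acidification, so that no racemic flavanone should be carried forward.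

Step 3
Reactants: 5 (E)-3-phenyl-1-(2,4,6-trihydroxyphenyl)prop-2-en-1-one
Product: 6 (2S)-5,7-dihydroxy-2-phenylchroman-4-one ((S)-pinocembrin)
Conditions: chalcone isomerase (recombinant, Medicago sativa), KH2PO4/K2HPO4 buffer (50 mM, pH 6.2), 5% DMSO, 10 °C, slow feed of 5; then pH 3, EtOAc
Reagents that add atoms: none
Why: Chalcone isomerase binds the enone of 5, its natural substrate type, and directs the 2'-phenoxide onto one face of the β-carbon in a 6-endo-trig oxa-Michael addition, so that C2 should be formed as S under enzyme control, the uncatalysed racemic closure being held back by the slightly acidic buffer, the low temperature and the slow feed.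

Step 4
Reactants: 6 (2S)-5,7-dihydroxy-2-phenylchroman-4-one; 7 3-methylbut-2-enoyl chloride
Product: 8 (2S)-5,7-dihydroxy-8-(3-methylbut-2-enoyl)-2-phenylchroman-4-one
Conditions: AlCl3 (3.5 equiv), 7 (1.05 equiv), PhNO2–CH2Cl2, 0 → 20 °C; ice/1 M HCl; chromatography
Reagents that add atoms: none
Why: In this Friedel–Crafts C-acylation AlCl3 ties the 5-oxygen and the C4 carbonyl into a chelate and the acylium ion from 7 enters ring A ortho to the 7-oxygen, which should give the C8 ketone as a main product (C8 lies between the 7-oxygen and the ring oxygen and para to the chelated oxygen) beside the C6 isomer that is removed by chromatography, while the new enone stays open as its aluminium chelate at low temperature and C2, never exposed to base and lacking a donor on ring B, should keep its S configuration.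

Step 5
Reactants: 9 pentan-3-one
Product: 10 (E)-trimethyl(pent-2-en-3-yloxy)silane
Conditions: LiN(iPr)2 (1.05 equiv), THF, −78 °C; Me3SiCl, −78 → 20 °C; pentane, filtration, distillation
Reagents that add atoms: chlorotrimethylsilane, C[Si](C)(C)Cl
Why: Deprotonation of the symmetrical ketone gives a single constitutional lithium enolate that Me3SiCl traps on oxygen (silyl enol ether formation), and the double-bond geometry, mainly E, is of no consequence because it disappears in the pyranone.

Step 6
Reactants: 10 (E)-trimethyl(pent-2-en-3-yloxy)silane; 11 propanedioyl dichloride (malonyl dichloride)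
Product: 12 6-ethyl-4-hydroxy-5-methylpyran-2-one
Conditions: Et2O, −78 → 20 °C, 16 h; evaporation, recrystallisation
Reagents that add atoms: none
Why: The silyl enol ether is C-acylated by one acid chloride group of 11 with loss of Me3SiCl, and the enol oxygen of the resulting 3,5-dioxo acid chloride then closes the lactone by 6-exo-trig acyl substitution with loss of HCl, which is the established malonyl dichloride route from enol ethers to 4-hydroxypyran-2-ones.

Step 7
Reactants: 12 6-ethyl-4-hydroxy-5-methylpyran-2-one; 13 N,N-dimethylmethyleneiminium iodide; 8 (2S)-5,7-dihydroxy-8-(3-methylbut-2-enoyl)-2-phenylchroman-4-one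
Product: 16 (2S)-6-[(6-ethyl-4-hydroxy-5-methyl-2-oxopyran-3-yl)methyl]-5,7-dihydroxy-8-(3-methylbut-2-enoyl)-2-phenylchroman-4-one, via Mannich base hydroiodide 14 (not isolated), via 3-methylidenepyran-2,4-dione 15 (not isolated)
Conditions: 12 (1.2 equiv), 13 (1.2 equiv), MeCN, 20 °C, 1 h; then 8, 60 °C; aqueous NH4Cl, chromatography
Reagents that add atoms: none
Why: Mannich reaction at the nucleophilic C3 of 12 gives 14, which on warming loses dimethylammonium iodide to the quinone-methide-like enone 15, and this is captured by C6 of 8, the only unsubstituted carbon of ring A, through conjugate addition and rearomatisation (the way methylene-bridged pyranone–acylphloroglucinol pairs are assembled), the weakly acidic medium sparing both the senecioyl enone and the base-sensitive C2 centre.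

Compound list
1 | 4-hydroxy-6-methylpyran-2-one | Cc1cc(O)cc(=O)o1 | starting material
2 | (E)-N-methoxy-N-methyl-3-phenylprop-2-enamide | CON(C)C(=O)/C=C/c1ccccc1 | starting material
3 | 4-hydroxy-6-[(E)-2-oxo-4-phenylbut-3-enyl]pyran-2-one | O=C(/C=C/c1ccccc1)Cc1cc(O)cc(=O)o1 | intermediate
4 | methyl (E)-3,5,7-trioxo-9-phenylnon-8-enoate, present as its magnesium chelate and not isolated (SMILES of the neutral ester) | COC(=O)CC(=O)CC(=O)CC(=O)/C=C/c1ccccc1 | intermediate
5 | (E)-3-phenyl-1-(2,4,6-trihydroxyphenyl)prop-2-en-1-one ((E)-2',4',6'-trihydroxychalcone) | O=C(/C=C/c1ccccc1)c1c(O)cc(O)cc1O | intermediate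
6 | (2S)-5,7-dihydroxy-2-phenylchroman-4-one ((S)-pinocembrin) | Oc1cc(O)cc2c1C(=O)C[C@@H](c1ccccc1)O2 | intermediate
7 | 3-methylbut-2-enoyl chloride | CC(C)=CC(Cl)=O | starting material
8 | (2S)-5,7-dihydroxy-8-(3-methylbut-2-enoyl)-2-phenylchroman-4-one | Oc1cc(O)c(C(=O)C=C(C)C)c2c1C(=O)C[C@@H](c1ccccc1)O2 | intermediate
9 | pentan-3-one | CCC(=O)CC | starting material
10 | (E)-trimethyl(pent-2-en-3-yloxy)silane (mainly E, geometry without consequence) | C/C=C(\CC)O[Si](C)(C)C | intermediate
11 | propanedioyl dichloride (malonyl dichloride) | O=C(Cl)CC(Cl)=O | starting material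
12 | 6-ethyl-4-hydroxy-5-methylpyran-2-one | CCc1oc(=O)cc(O)c1C | intermediate
13 | N,N-dimethylmethyleneiminium iodide | C=[N+](C)C.[I-] | starting material
14 | 3-[(dimethylamino)methyl]-6-ethyl-4-hydroxy-5-methylpyran-2-one hydroiodide (not isolated) | CCc1oc(=O)c(C[NH+](C)C)c(O)c1C.[I-] | intermediate
15 | 6-ethyl-5-methyl-3-methylidenepyran-2,4-dione (not isolated) | CCC1=C(C)C(=O)C(=C)C(=O)O1 | intermediate
16 | (2S)-6-[(6-ethyl-4-hydroxy-5-methyl-2-oxopyran-3-yl)methyl]-5,7-dihydroxy-8-(3-methylbut-2-enoyl)-2-phenylchroman-4-one | CCc1oc(=O)c(Cc2c(O)c(C(=O)C=C(C)C)c3c(c2O)C(=O)C[C@@H](c2ccccc2)O3)c(O)c1C | target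

Total step count: 7. Longest linear sequence: 5 steps (steps 1, 2, 3, 4 and 7); the pyranone branch (steps 5 and 6) joins in step 7.

Steps most likely to fail

Step 4. The acylium ion may attack C6 as readily as C8 or acylate twice, and the Lewis acid may close the 7-hydroxyl onto the new enone or open ring C and so erode C2. The fallback sets out from 6 and comes back at 16. The two substitutions of ring A are done in the opposite order, so that the acyl group enters when only one ring carbon is left. Pyranone 12 is converted with 13 in MeCN into 14 and warmed with an excess of 6, so that 15 alkylates the still unacylated, more nucleophilic ring A under neutral conditions. The C6-alkylated isomer (2S)-6-[(6-ethyl-4-hydroxy-5-methyl-2-oxopyran-3-yl)methyl]-5,7-dihydroxy-2-phenylchroman-4-one F1 is separated from its C8 isomer and from recovered 6. It is then acylated with 7 (AlCl3, PhNO2–CH2Cl2, 0 °C), which can only take place at C8 and gives 16.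

Step 2. The opened chain may fold by aldol instead of Claisen condensation or relactonise, and ring C may close without stereocontrol while the mixture passes through neutral pH on work-up. The fallback sets out from 2 and comes back at 5. Ring A is taken from an intact phloroglucinol instead of being built. 1,3,5-Tris(methoxymethoxy)benzene F2 is lithiated between two acetal oxygens (n-BuLi, THF, 0 °C) to [2,4,6-tris(methoxymethoxy)phenyl]lithium F3. This adds once to amide 2 (−78 °C, then 1 M HCl) and should give (E)-3-phenyl-1-[2,4,6-tris(methoxymethoxy)phenyl]prop-2-en-1-one F4. Cleavage of the three acetals with HCl in MeOH at 20 °C, stopped before acid-catalysed ring closure sets in, gives 5.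

Step 3. Spontaneous ring closure may compete with the enzyme when substrate solubility or enzyme activity is low, which lowers the enantiomeric purity, and this cannot be repaired later. The fallback sets out from 5 and comes back at 6. Compound 5 is cyclised without stereocontrol (NaOAc, EtOH, reflux) to racemic 5,7-dihydroxy-2-phenylchroman-4-one F5. This is resolved by preparative chromatography on a cellulose tris(3,5-dimethylphenylcarbamate) stationary phase, and the S enantiomer is 6. The (2R)-5,7-dihydroxy-2-phenylchroman-4-one F6 can be racemised again through the chalcone with NaOAc and recycled.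

Further compounds
F1 | step 4 | (2S)-6-[(6-ethyl-4-hydroxy-5-methyl-2-oxopyran-3-yl)methyl]-5,7-dihydroxy-2-phenylchroman-4-one | CCc1oc(=O)c(Cc2c(O)cc3c(c2O)C(=O)C[C@@H](c2ccccc2)O3)c(O)c1C
F2 | step 2 | 1,3,5-tris(methoxymethoxy)benzene | COCOc1cc(OCOC)cc(OCOC)c1
F3 | step 2 | [2,4,6-tris(methoxymethoxy)phenyl]lithium | [Li]c1c(OCOC)cc(OCOC)cc1OCOC
F4 | step 2 | (E)-3-phenyl-1-[2,4,6-tris(methoxymethoxy)phenyl]prop-2-en-1-one | COCOc1cc(OCOC)c(C(=O)/C=C/c2ccccc2)c(OCOC)c1
F5 | step 3 | racemic 5,7-dihydroxy-2-phenylchroman-4-one | Oc1cc(O)cc2c1C(=O)CC(c1ccccc1)O2
F6 | step 3 | (2R)-5,7-dihydroxy-2-phenylchroman-4-one | Oc1cc(O)cc2c1C(=O)C[C@H](c1ccccc1)O2
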